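5 questions stand on one charge sent through 4 set-ups.

| flask | starting material | protic impurity | precatalyst | added ligand | remark | time |
|---|---|---|---|---|---|---|
| summer | 0.050 M | 0.025 M | 1.3 µM | 7.5 µM | run made earlier |  |
| noon | 0.050 M | 0.025 M | 0.65 µM | 7.5 µM | run made earlier |  |
| dusk | 0.050 M | 0.025 M | 2.6 µM | 7.5 µM | run made earlier |  |
| autumn | 0.025 M | 0.025 M | 1.3 µM | 7.5 µM | run made earlier |  |
| violet | 0.050 M | 0.0250 M | 1.3 µM | 7.5 µM | a single well-mixed tank run continuously and read at steady state, 60.0 min in it on average |  |
| green | 0.050 M | 0.0250 M | 1.3 µM | 7.5 µM | everything together in a closed stirred flask, run for 20 min | 20 min |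
| blue | 0.050 M (fed, over 16.0 min) | 0.0250 M | 1.3 µM | 7.5 µM | all but starting material at the start; starting material goes in evenly over 16.0 min, the run ends at 20 min | 20 min |
| teal | 0.050 M | 0.0250 M | 1.3 µM | 7.5 µM | a single well-mixed tank run continuously and read at steady state, 20 min in it on average |  |

- summer (time / min: product / %, starting material / %): 2.00: 0.1, 82.1; 4.00: 2.6, 73.0; 6.00: 4.8, 64.9; 8.00: 8.4, 57.7; 10.0: 9.3, 50.6; 12.0: 13.0, 46.6
- noon (time / min: product / %, starting material / %): 0.833: 0, 92.5; 2.50: 0.1, 80.2; 4.00: 1.9, 73.0; 6.00: 2.3, 65.9; 10.0: 4.8, 56.0; 12.0: 7.1, 53.6
- dusk (time / min: product / %, starting material / %): 0.833: 0, 92.3; 2.50: 2.0, 79.2; 4.00: 4.4, 70.5; 6.00: 9.3, 59.0; 10.0: 20.9, 42.6; 12.0: 26.1, 34.9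
- autumn (time / min: product / %, starting material / %): 2.50: 1.1, 78.3; 5.00: 3.9, 62.4; 8.00: 7.4, 49.2; 10.0: 9.0, 41.5; 12.0: 10.9, 36.0

(each reading ± 0.5 percentage points)

* the set-up with the highest amount of product at the outlet or at the end, in percent of the starting material put in ("none" if the first two lie within 2 percentage points) (violet / green / blue / teal / none)
* amount of product at the outlet or at the end, in percent of the starting material put in, violet
* amount of product at the outlet or at the end, in percent of the starting material put in, green
* amount of product at the outlet or at the end, in percent of the starting material put in, blue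
* amount of product at the outlet or at the end, in percent of the starting material put in, teal

- the stated concentrations are those of everything mixed, before any reaction; amounts are the same in each set-up
- the feed brings no volume worth counting
- the earlier runs were made in a closed, stirred flask

The bench rule is a half-life. In the summer run starting material reads 50.6 % after 10.0 min, about half of the charge, so I expect a quarter at 20 min. But product then reads 9.3 %, and the rest has gone elsewhere. At 12.0 min, starting material and product together read 60.7 % in the noon run and 61.0 % in the dusk run, although dusk has 4.00 times the precatalyst. I take this loss to be starting material reacting with protic impurity, one to one.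

Here the half-life meets its border. Protic impurity is the limiting reagent of that waste, and the ratio of the charges gives the waste ceiling 50.0 %, the largest share of the charge that the impurity can take.

The second-order rate integrates in closed form. In autumn the two charges are equal, so wasted over unwasted grows in proportion to time. Neglecting the draw of product on starting material, the autumn reading at 10.0 min gives 49.5 % wasted, hence a waste clock of 10.2 min. With the charges of green, the fraction of impurity left is 1/(2·exp(t/clock) − 1); for violet, the steady balance gives a quadratic.

| set-up | time over clock | impurity left | waste, share of charge |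
|---|---|---|---|
| green | 1.96 | 7.57 % | 46.2 % |
| violet | 5.88 | 13.1 % | 43.5 % |

Violet has 3.00 times the time of green, yet in this reckoning it wastes less. So I choose violet.

The forecast reads violet, with 44 % in violet, 24 % in green, 15 % in blue and 21 % in teal, “because the long residence time outweighs the waste”.

The flask gives violet: violet 41.5 %, green 24.6 %, blue 21.5 %, teal 26.1 %.

    starting material + enzyme → product + enzyme, rate k1*[starting material]^2*[enzyme]/(1 + ([starting material]/Kh1)^2) (21.8 mM, k = 5.40 × 10⁵ M⁻² s⁻¹)
    precatalyst ⇌ enzyme (K = 0.540, k = 0.00160 s⁻¹)
    enzyme + added ligand ⇌ idle complex, settled at all times (K = 1.10 × 10⁶ M⁻¹)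
    starting material + protic impurity → quenched substrate (k = 0.0691 M⁻¹ s⁻¹)

In green, the half-life of starting material against protic impurity alone, at the concentrations as charged, is 6.7 min, and the half-life of precatalyst turning into enzyme, forward step alone, is 7.2 min, which puts the two within 0.500 min of each other. The equilibrium constant of enzyme with added ligand, times added ligand at the start, is 8.2. The ceiling of 50.0 % leaves 50.0 % of a charge beyond the impurity's reach, and violet's 41.5 % stands below that. Blue, left for 200 min, gives 49.1 %.

The data are simulated for substances that don't exist, noise included.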